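**Plan**
The target is an achiral tetraphenol. A CH2 bridge joins ring A (bridge ortho to its arm and to its OH) to ring B (bridge para to its arm, between OH and OMe), and each core ring carries a CH2–CH2 arm to a guaiacyl ring (ring C on ring A, ring D on ring B).
Enabling feature: in each ArCH2–CH2Ar arm both carbons are benzylic. Each central C–C bond can therefore be traced back to a CH2–SO2–CH2 unit that contracts with loss of SO2, and these two bonds are cut first, at the stilbene level.
Next cuts: the four C–S bonds (a core bis-benzylic dibromide plus two O-benzylvanillyl thiol equivalents), then the bond from the bridge carbon to ring B (ring A aldehyde plus ring B aryllithium).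
Forward order: all four benzene rings are bought. Rings A and B are joined first, through a temporary phthalide lactone that is opened again; rings C and D are then tied on through sulfur, both sulfones are contracted in one operation, and one hydrogenation finishes the synthesis.
Oxygen pattern: the ring A OH comes from chelation-directed demethylation next to the aldehyde. The ring B pattern comes from a purchased resorcinol monomethyl ether ester that is lithiated between its two oxygens.
Stereochemistry: the target has none; the single racemic centre of the phthalide and the alkene geometry are both erased on the way.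

Key step: step 16

Remark on the chemistry: in the key step the chlorine is drawn on the core-side α-carbon of each sulfone. Chlorination at the guaiacyl-side α-carbon leads to the same episulfone and the same alkene.

**Step 1**
Reactants: 1 methyl 3,5-dimethoxybenzoate
Product: 3 methyl 2-formyl-3,5-dimethoxybenzoate, via aryl iminium chloride 2 (not isolated)
Conditions: POCl3, DMF, 0 to 90 °C; then ice–water
Reagents that add atoms: N,N-dimethylformamide, CN(C)C=O; water, O
Why: Vilsmeier–Haack formylation attacks C-2, ortho to one methoxy group and para to the other as is usual for resorcinol diethers, and the iminium salt 2 deactivates the ring against a second attack until water releases the aldehyde.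

**Step 2**
Reactants: 3 methyl 2-formyl-3,5-dimethoxybenzoate
Product: 5 methyl 2-formyl-3-hydroxy-5-methoxybenzoate, via aryloxydichloroborane 4 (not isolated)
Conditions: BCl3 (1.2 equiv), CH2Cl2, −78 to 0 °C; then H2O
Reagents that add atoms: none
Why: In this chelation-directed aryl methyl ether cleavage boron is held between the aldehyde oxygen and the adjacent 3-methoxy oxygen, so chloride removes only that methyl group, while the 5-methoxy group and the ester methyl cannot form such a six-membered chelate and should stay.

**Step 3**
Reactants: 5 methyl 2-formyl-3-hydroxy-5-methoxybenzoate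
Product: 6 methyl 3-(benzyloxy)-2-formyl-5-methoxybenzoate
Conditions: BnBr, K2CO3, DMF, 50 °C
Reagents that add atoms: benzyl bromide, BrCc1ccccc1
Why: Williamson ether synthesis at the only acidic OH, with a carbonate base that touches neither the aldehyde nor the ester.

**Step 4**
Reactants: 7 methyl 3-hydroxy-5-methoxybenzoate
Product: 8 methyl 3-methoxy-5-(methoxymethoxy)benzoate
Conditions: MOMCl, i-Pr2NEt, CH2Cl2, 0 °C to rt
Reagents that add atoms: chloromethyl methyl ether, COCCl
Why: Standard O-alkylation of a phenol to its methoxymethyl acetal, which installs the group that will direct the lithiation in step 7.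

**Step 5**
Reactants: 8 methyl 3-methoxy-5-(methoxymethoxy)benzoate
Product: 9 [3-methoxy-5-(methoxymethoxy)phenyl]methanol
Conditions: LiAlH4, THF, 0 °C
Reagents that add atoms: none
Why: Hydride reduction of an ester to the primary alcohol, under which the acetal and the aryl ether are inert.

**Step 6**
Reactants: 9 [3-methoxy-5-(methoxymethoxy)phenyl]methanol
Product: 10 tert-butyl{[3-methoxy-5-(methoxymethoxy)phenyl]methoxy}dimethylsilane
Conditions: TBSCl, imidazole, DMF, rt
Reagents that add atoms: tert-butyldimethylsilyl chloride, CC(C)(C)[Si](C)(C)Cl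
Why: Routine silylation of a primary alcohol, giving a bulky, poorly coordinating ether that removes the acidic proton and shields the two ring positions next to the side chain.

**Step 7**
Reactants: 10 tert-butyl{[3-methoxy-5-(methoxymethoxy)phenyl]methoxy}dimethylsilane; 6 methyl 3-(benzyloxy)-2-formyl-5-methoxybenzoate
Product: 13 racemic 4-(benzyloxy)-3-[4-({[tert-butyl(dimethyl)silyl]oxy}methyl)-2-methoxy-6-(methoxymethoxy)phenyl]-6-methoxy-2-benzofuran-1(3H)-one, via ring B aryllithium 11 (not isolated), via lithium alkoxide 12 (not isolated)
Conditions: 10, n-BuLi, THF, 0 °C; then 6, THF, −78 °C to rt; then H2O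
Reagents that add atoms: none
Why: Directed ortho-metalation removes the ring proton flanked by the OMOM and OMe groups, the aryllithium adds to the aldehyde far faster than to the ester at low temperature, and the alkoxide closes the five-membered lactone on warming, as is usual for 2-formylbenzoates; the new centre forms as a racemate and is removed in step 8.

**Step 8**
Reactants: 13 racemic 3-arylphthalide
Product: 14 3-(benzyloxy)-2-{[2-hydroxy-4-(hydroxymethyl)-6-methoxyphenyl]methyl}-5-methoxybenzoic acid
Conditions: Et3SiH (excess), TFA, CH2Cl2, trace H2O, 0 °C to rt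
Reagents that add atoms: none
Why: Ionic hydrogenation of a 3-arylphthalide to a 2-benzylbenzoic acid should be easy here because the lactone C–O bond ionises to a diarylmethyl cation carrying four ortho or para alkoxy donors; the silane reduces that cation irreversibly and scavenges the methoxymethyl cation, and the same acid frees the ring B phenol and the primary alcohol, whose own cation has only meta alkoxy groups and is not reduced.

**Step 9**
Reactants: 14 3-(benzyloxy)-2-{[2-hydroxy-4-(hydroxymethyl)-6-methoxyphenyl]methyl}-5-methoxybenzoic acid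
Product: 15 benzyl 3-(benzyloxy)-2-{[2-(benzyloxy)-4-(hydroxymethyl)-6-methoxyphenyl]methyl}-5-methoxybenzoate
Conditions: BnBr (2.5 equiv), K2CO3, DMF, 50 °C
Reagents that add atoms: benzyl bromide, BrCc1ccccc1
Why: Williamson etherification and carboxylate alkylation occur together because K2CO3 deprotonates only the phenol and the acid, so the primary alcohol stays free, and any ring A benzyl ether lost in step 8 would be restored here.

**Step 10**
Reactants: 15 benzyl ester
Product: 16 core diol [3-(benzyloxy)-2-{[2-(benzyloxy)-4-(hydroxymethyl)-6-methoxyphenyl]methyl}-5-methoxyphenyl]methanol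
Conditions: LiAlH4, THF, 0 °C to rt
Reagents that add atoms: none
Why: Hydride reduction of the ester gives the second CH2OH group, and aryl benzyl and methyl ethers are inert to LiAlH4.

**Step 11**
Reactants: 16 core diol
Product: 17 core dibromide 1-(benzyloxy)-2-{[2-(benzyloxy)-4-(bromomethyl)-6-methoxyphenyl]methyl}-3-(bromomethyl)-5-methoxybenzene
Conditions: PBr3, CH2Cl2, 0 °C
Reagents that add atoms: phosphorus tribromide, BrP(Br)Br
Why: Both primary benzylic alcohols are brominated through their phosphite esters; the alkoxy groups sit meta to each CH2Br, so the bromides should be as stable as 3,5-dimethoxybenzyl bromide, and both ring B positions ortho to the bridge are occupied, which rules out Friedel–Crafts cyclisation.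

**Step 12**
Reactants: 18 vanillyl alcohol
Product: 19 [4-(benzyloxy)-3-methoxyphenyl]methanol
Conditions: BnBr, K2CO3, acetone, reflux
Reagents that add atoms: benzyl bromide, BrCc1ccccc1
Why: Chemoselective Williamson ether synthesis, since the carbonate deprotonates the phenol but not the benzylic alcohol.

**Step 13**
Reactants: 19 [4-(benzyloxy)-3-methoxyphenyl]methanol
Product: 20 S-[4-(benzyloxy)-3-methoxybenzyl] ethanethioate
Conditions: PPh3, DIAD, AcSH, THF, 0 °C to rt
Reagents that add atoms: thioacetic acid, CC(=O)S
Why: Mitsunobu thioesterification of a primary benzylic alcohol under neutral conditions gives a storable, oxidation-resistant thiol equivalent.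

**Step 14**
Reactants: 17 core dibromide; 20 S-[4-(benzyloxy)-3-methoxybenzyl] ethanethioate (2 equiv)
Product: 22 core bis-sulfide (17 with each Br replaced by S–CH2–(4-benzyloxy-3-methoxyphenyl)), via benzylic thiol 21 (not isolated)
Conditions: 20, K2CO3, degassed MeOH–THF, rt; then 17, rt
Reagents that add atoms: none
Why: Methanolysis of the thioacetate releases the thiolate in the flask, and this soft nucleophile displaces both primary benzylic bromides by SN2 much faster than methanol does, while exclusion of air suppresses disulfide formation.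

**Step 15**
Reactants: 22 core bis-sulfide
Product: 23 core bis(4-benzyloxy-3-methoxybenzylsulfonylmethyl) diarylmethane (bis-sulfone)
Conditions: mCPBA (4.5 equiv), CH2Cl2, 0 °C to rt
Reagents that add atoms: 3-chloroperoxybenzoic acid, OOC(=O)c1cccc(Cl)c1
Why: Peracid oxidation of sulfides to sulfones, in which sulfur is by far the most nucleophilic site, so the alkoxyarenes and the benzylic CH2 groups should be left alone at this temperature.

**Step 16**
Reactants: 23 bis-sulfone
Product: 26 tetra-O-benzyl (E,E)-bis-stilbene, via bis(alpha-chlorosulfone) 24 (not isolated), via bis(episulfone) 25 (not isolated)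
Conditions: powdered KOH (excess), CCl4, t-BuOH, H2O, 25 to 60 °C
Reagents that add atoms: none
Why: Hydroxide deprotonates each dibenzyl sulfone at an α-carbon, the carbanion takes chlorine from CCl4 to give 24, deprotonation at the α′-carbon and intramolecular 1,3-displacement of chloride give the episulfones 25, and cheletropic loss of SO2 leaves the two stilbene double bonds. The closest known reaction type is the Ramberg–Bäcklund reaction of dibenzyl sulfones with in situ halogenation, which is also known in twofold form. No ring of the product is closed; the only closure is the transient 3-exo-tet formation of each thiirane dioxide, which is lost again on extrusion. No stereocentre is created, and E geometry should prevail because base equilibrates each episulfone to its trans form before extrusion, although either geometry serves since step 17 saturates both bonds. The step needs halogenation and deprotonation at the four sulfone α-CH2 groups and not at the bridging diarylmethane CH2 or the O-benzyl CH2 groups, and the much higher acidity of a benzylic sulfone compared with an electron-rich diarylmethane or a benzyl ether secures this. Crossed rather than homo-coupling of carbons that all began as electrophilic benzylic centres is secured by the sulfur tether, which ties each core carbon to exactly one guaiacyl carbon.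

**Step 17**
Reactants: 26 tetra-O-benzyl (E,E)-bis-stilbene
Product: 27 2-{[2-hydroxy-4-[2-(4-hydroxy-3-methoxyphenyl)ethyl]-6-methoxyphenyl]methyl}-3-[2-(4-hydroxy-3-methoxyphenyl)ethyl]-5-methoxyphenol (CNP0079001.0)
Conditions: H2 (1 atm), Pd/C, EtOAc–MeOH, rt
Reagents that add atoms: none
Why: Heterogeneous catalytic hydrogenation saturates both stilbene double bonds and hydrogenolyses all four aryl benzyl ethers in one operation, while the methyl ethers and the diarylmethane bridge are inert; 26 should be freed of sulfur-containing traces beforehand.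

**Compound list**
1 | methyl 3,5-dimethoxybenzoate | COC(=O)c1cc(OC)cc(OC)c1 | starting material
2 | [2,4-dimethoxy-6-(methoxycarbonyl)phenyl]methylidene(dimethyl)ammonium chloride | COC(=O)c1cc(OC)cc(OC)c1C=[N+](C)C.[Cl-] | intermediate (not isolated)
3 | methyl 2-formyl-3,5-dimethoxybenzoate | COC(=O)c1cc(OC)cc(OC)c1C=O | intermediate
4 | methyl 3-[(dichloroboranyl)oxy]-2-formyl-5-methoxybenzoate | COC(=O)c1cc(OC)cc(OB(Cl)Cl)c1C=O | intermediate (not isolated)
5 | methyl 2-formyl-3-hydroxy-5-methoxybenzoate | COC(=O)c1cc(OC)cc(O)c1C=O | intermediate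
6 | methyl 3-(benzyloxy)-2-formyl-5-methoxybenzoate | COC(=O)c1cc(OC)cc(OCc2ccccc2)c1C=O | intermediate
7 | methyl 3-hydroxy-5-methoxybenzoate | COC(=O)c1cc(O)cc(OC)c1 | starting material
8 | methyl 3-methoxy-5-(methoxymethoxy)benzoate | COCOc1cc(OC)cc(C(=O)OC)c1 | intermediate
9 | [3-methoxy-5-(methoxymethoxy)phenyl]methanol | COCOc1cc(OC)cc(CO)c1 | intermediate
10 | tert-butyl{[3-methoxy-5-(methoxymethoxy)phenyl]methoxy}dimethylsilane | COCOc1cc(OC)cc(CO[Si](C)(C)C(C)(C)C)c1 | intermediate
11 | [4-({[tert-butyl(dimethyl)silyl]oxy}methyl)-2-methoxy-6-(methoxymethoxy)phenyl]lithium | COCOc1cc(CO[Si](C)(C)C(C)(C)C)cc(OC)c1[Li] | intermediate (not isolated)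
12 | racemic lithium alkoxide of methyl 3-(benzyloxy)-2-{hydroxy[4-({[tert-butyl(dimethyl)silyl]oxy}methyl)-2-methoxy-6-(methoxymethoxy)phenyl]methyl}-5-methoxybenzoate | COC(=O)c1cc(OC)cc(OCc2ccccc2)c1C([O-])c1c(OCOC)cc(CO[Si](C)(C)C(C)(C)C)cc1OC.[Li+] | intermediate (not isolated)
13 | racemic 4-(benzyloxy)-3-[4-({[tert-butyl(dimethyl)silyl]oxy}methyl)-2-methoxy-6-(methoxymethoxy)phenyl]-6-methoxy-2-benzofuran-1(3H)-one | O=C1OC(c2c(OCOC)cc(CO[Si](C)(C)C(C)(C)C)cc2OC)c2c(OCc3ccccc3)cc(OC)cc12 | intermediate
14 | 3-(benzyloxy)-2-{[2-hydroxy-4-(hydroxymethyl)-6-methoxyphenyl]methyl}-5-methoxybenzoic acid | OC(=O)c1cc(OC)cc(OCc2ccccc2)c1Cc1c(O)cc(CO)cc1OC | intermediate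
15 | benzyl 3-(benzyloxy)-2-{[2-(benzyloxy)-4-(hydroxymethyl)-6-methoxyphenyl]methyl}-5-methoxybenzoate | O=C(OCc1ccccc1)c1cc(OC)cc(OCc2ccccc2)c1Cc1c(OCc2ccccc2)cc(CO)cc1OC | intermediate
16 | [3-(benzyloxy)-2-{[2-(benzyloxy)-4-(hydroxymethyl)-6-methoxyphenyl]methyl}-5-methoxyphenyl]methanol (core diol) | OCc1cc(OC)cc(OCc2ccccc2)c1Cc1c(OCc2ccccc2)cc(CO)cc1OC | intermediate
17 | 1-(benzyloxy)-2-{[2-(benzyloxy)-4-(bromomethyl)-6-methoxyphenyl]methyl}-3-(bromomethyl)-5-methoxybenzene (core dibromide) | BrCc1cc(OC)cc(OCc2ccccc2)c1Cc1c(OCc2ccccc2)cc(CBr)cc1OC | intermediate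
18 | vanillyl alcohol, 4-(hydroxymethyl)-2-methoxyphenol | COc1cc(CO)ccc1O | starting material
19 | [4-(benzyloxy)-3-methoxyphenyl]methanol | COc1cc(CO)ccc1OCc1ccccc1 | intermediate
20 | S-[4-(benzyloxy)-3-methoxybenzyl] ethanethioate | CC(=O)SCc1ccc(OCc2ccccc2)c(OC)c1 | intermediate
21 | [4-(benzyloxy)-3-methoxyphenyl]methanethiol, present as its potassium thiolate | SCc1ccc(OCc2ccccc2)c(OC)c1 | intermediate (not isolated)
22 | core bis(4-benzyloxy-3-methoxybenzylsulfanylmethyl) diarylmethane (bis-sulfide) | COc1cc(OCc2ccccc2)c(Cc2c(OCc3ccccc3)cc(CSCc3ccc(OCc4ccccc4)c(OC)c3)cc2OC)c(CSCc2ccc(OCc3ccccc3)c(OC)c2)c1 | intermediate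
23 | core bis(4-benzyloxy-3-methoxybenzylsulfonylmethyl) diarylmethane (bis-sulfone) | COc1cc(OCc2ccccc2)c(Cc2c(OCc3ccccc3)cc(CS(=O)(=O)Cc3ccc(OCc4ccccc4)c(OC)c3)cc2OC)c(CS(=O)(=O)Cc2ccc(OCc3ccccc3)c(OC)c2)c1 | intermediate
24 | bis(α-chlorosulfone): 23 with one chlorine on the core-side α-carbon of each sulfone (mixture of stereoisomers) | COc1cc(OCc2ccccc2)c(Cc2c(OCc3ccccc3)cc(C(Cl)S(=O)(=O)Cc3ccc(OCc4ccccc4)c(OC)c3)cc2OC)c(C(Cl)S(=O)(=O)Cc2ccc(OCc3ccccc3)c(OC)c2)c1 | intermediate (not isolated)
25 | bis(episulfone): each arm a 2,3-diarylthiirane 1,1-dioxide (mixture of stereoisomers) | COc1cc(OCc2ccccc2)c(Cc2c(OCc3ccccc3)cc(C3C(c4ccc(OCc5ccccc5)c(OC)c4)S3(=O)=O)cc2OC)c(C2C(c3ccc(OCc4ccccc4)c(OC)c3)S2(=O)=O)c1 | intermediate (not isolated)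
26 | tetra-O-benzyl (E,E)-bis-stilbene | COc1cc(OCc2ccccc2)c(Cc2c(OCc3ccccc3)cc(/C=C/c3ccc(OCc4ccccc4)c(OC)c3)cc2OC)c(/C=C/c2ccc(OCc3ccccc3)c(OC)c2)c1 | intermediate
27 | 2-{[2-hydroxy-4-[2-(4-hydroxy-3-methoxyphenyl)ethyl]-6-methoxyphenyl]methyl}-3-[2-(4-hydroxy-3-methoxyphenyl)ethyl]-5-methoxyphenol (CNP0079001.0, achiral) | COc1cc(O)c(Cc2c(O)cc(CCc3ccc(O)c(OC)c3)cc2OC)c(CCc2ccc(O)c(OC)c2)c1 | target

**Step count**
Total steps: 17.
Longest linear sequence: 12 steps (1–3, 7–11, 14–17). The ring B branch 4–6 is of equal length, and the thioacetate branch 12–13 is shorter.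

**Steps most likely to fail**

*Step 7.* Three things may go wrong:
- The aryllithium may add to the ester carbonyl of 6, or to the lactone as it forms.
- Addition to an aldehyde flanked by two ortho substituents may be slow enough for the organolithium to decay.
- Metalation may stray to the ring positions beside the silyloxymethyl group.

Fallback: the ester is taken out of play. Setting out from 6, saponification (LiOH, THF–H2O) gives 3-(benzyloxy)-2-formyl-5-methoxybenzoic acid F1. Its lithium carboxylate, formed with LiN(SiMe3)2, is inert to 11, so the addition can be run warmer and with excess nucleophile, and it stops at the alkoxide–carboxylate stage where no lactone is present to be attacked. Mild acidification gives the racemic hydroxy acid F2, which lactonises spontaneously and comes back to the route at 13.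

*Step 8.* One acid treatment has to do three jobs, and several processes could spoil it:
- Removal of the silyl or acetal group may be incomplete.
- The ring A benzyl ether may be lost.
- The liberated methoxymethyl cation may re-alkylate the electron-rich rings.
- Ipso-protonation may fragment the newly formed diarylmethane.

Fallback: hydride transfer to a cation is replaced by catalytic hydrogenolysis, and the deprotection is done separately. Setting out from 13, H2 over Pd/C in EtOAc–AcOH cleaves the benzhydrylic lactone C–O bond together with the ring A benzyl ether to give the silyl- and acetal-protected phenol acid F3. Dilute HCl in MeOH at rt then removes the acetal and the silyl ether to give the trihydroxy acid F4. Threefold benzylation (BnBr, K2CO3, DMF) comes back to the route at 15.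

*Step 16.* Three processes could interfere:
- The α-carbons may be over-chlorinated.
- Dichlorocarbene generated from CCl4 may add to the electron-rich double bonds.
- The more hindered ring A sulfone, or poorly soluble material, may react slowly, so that only one arm contracts.

Fallback: the same two C=C bonds are formed by olefination. Setting out from 17, a Michaelis–Arbuzov reaction with P(OEt)3 at 130 °C gives the tetraethyl bis-phosphonate F5. A twofold Horner–Wadsworth–Emmons reaction with commercial 4-(benzyloxy)-3-methoxybenzaldehyde (KOtBu, THF, 0 °C to rt) comes back to the route at 26.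

**Further compounds**
F1 | step 7 | 3-(benzyloxy)-2-formyl-5-methoxybenzoic acid | OC(=O)c1cc(OC)cc(OCc2ccccc2)c1C=O
F2 | step 7 | racemic 3-(benzyloxy)-2-{hydroxy[4-({[tert-butyl(dimethyl)silyl]oxy}methyl)-2-methoxy-6-(methoxymethoxy)phenyl]methyl}-5-methoxybenzoic acid | OC(=O)c1cc(OC)cc(OCc2ccccc2)c1C(O)c1c(OCOC)cc(CO[Si](C)(C)C(C)(C)C)cc1OC
F3 | step 8 | 2-{[4-({[tert-butyl(dimethyl)silyl]oxy}methyl)-2-methoxy-6-(methoxymethoxy)phenyl]methyl}-3-hydroxy-5-methoxybenzoic acid | OC(=O)c1cc(OC)cc(O)c1Cc1c(OCOC)cc(CO[Si](C)(C)C(C)(C)C)cc1OC
F4 | step 8 | 3-hydroxy-2-{[2-hydroxy-4-(hydroxymethyl)-6-methoxyphenyl]methyl}-5-methoxybenzoic acid | OC(=O)c1cc(OC)cc(O)c1Cc1c(O)cc(CO)cc1OC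
F5 | step 16 | tetraethyl bis-phosphonate (17 with each Br replaced by P(O)(OEt)2) | CCOP(=O)(OCC)Cc1cc(OC)cc(OCc2ccccc2)c1Cc1c(OCc2ccccc2)cc(CP(=O)(OCC)OCC)cc1OC
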